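The piperidine is cut at N1–C6 and C3–C4. The key step exploits that piperidine C2 carries both N1 and the phloroglucinol ring (ring A): N1–C2–C3 is therefore the aza-enolate of an aryl methyl ketimine, a 1,3-C,N-dinucleophile, and C4–C6 a 1,3-dielectrophile. In one flask the (R)-N-tert-butanesulfinyl ketimine of a symmetric 2,6-dibenzyloxy-4-(methoxymethoxy)acetophenone is C-alkylated with 1-chloro-3-iodopropane, reduced under auxiliary control and closed by N-alkylation, giving the (S)-2-arylpiperidine. The symmetry of ring A and its unique para oxygen then fix the flavanone regiochemistry; C2 of the pyranone ring is set by rhodium-catalysed asymmetric arylation of a chromone.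

Key step: step 4

Assumption: the target is read as the (2S)-flavanone carrying an (S)-configured piperidine C2 at C6, and the (S)-configured rhodium catalyst of step 8 is taken to select the chromone face as it does for cyclohexenone, which corresponds to 2S (the enantiomeric ligand would serve otherwise).

Step 1
Reactants: 1 2',4',6'-trihydroxyacetophenone
Product: 2 1-[2,6-dihydroxy-4-(methoxymethoxy)phenyl]ethan-1-one
Conditions: MOMCl (1.0 equiv), iPr2NEt, CH2Cl2, 0 °C
Reagents that add atoms: chloromethyl methyl ether (COCCl)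
Why: Williamson-type O-alkylation; the 4-OH lies para to the acetyl group and, unlike the two chelated ortho phenols, is free and the most acidic, so one equivalent of MOMCl should etherify it selectively.

Step 2
Reactants: 2 1-[2,6-dihydroxy-4-(methoxymethoxy)phenyl]ethan-1-one
Product: 3 1-[2,6-bis(benzyloxy)-4-(methoxymethoxy)phenyl]ethan-1-one
Conditions: BnBr (2.5 equiv), K2CO3, DMF, 70 °C
Reagents that add atoms: benzyl bromide (BrCc1ccccc1)
Why: Williamson etherification with excess benzyl bromide and carbonate in warm DMF should overcome the hydrogen bonding of both ortho phenols, and the MOM acetal is stable to base.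

Step 3
Reactants: 3 1-[2,6-bis(benzyloxy)-4-(methoxymethoxy)phenyl]ethan-1-one; 4 (R)-2-methylpropane-2-sulfinamide
Product: 5 (R,E)-N-{1-[2,6-bis(benzyloxy)-4-(methoxymethoxy)phenyl]ethylidene}-2-methylpropane-2-sulfinamide
Conditions: Ti(OEt)4 (3 equiv), toluene, 90 °C
Reagents that add atoms: none
Why: Ti(OEt)4-mediated condensation of a ketone with tert-butanesulfinamide (Ellman ketimine formation), the titanium alkoxide acting as Lewis acid and water scavenger; the bulky aryl group should place the sulfinyl group anti to it (E).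

Step 4
Reactants: 5 (R,E)-N-{1-[2,6-bis(benzyloxy)-4-(methoxymethoxy)phenyl]ethylidene}-2-methylpropane-2-sulfinamide; 6 1-chloro-3-iodopropane
Product: 9 (2S)-2-[2,6-bis(benzyloxy)-4-(methoxymethoxy)phenyl]-1-[(R)-tert-butylsulfinyl]piperidine, via δ-chloro sulfinyl ketimine 7 (not isolated), via open-chain chloro sulfinamide 8 (not isolated)
Conditions: LiN(iPr)2 (LDA), THF, −78 °C; then 6, DMPU, −78 → −20 °C; then LiBHEt3 (1.05 equiv), −78 °C; then warm to 50 °C
Reagents that add atoms: none
Why: LDA removes a methyl proton of 5 to give the lithium aza-enolate, whose carbon (the future piperidine C3) displaces iodide of 6 in preference to chloride, forming C3–C4 and giving ketimine 7. LiBHEt3 then reduces the C=N bond through the open, non-chelated transition state typical of trialkylborohydrides, in which the (R)-sulfinyl auxiliary shields one face of the E-ketimine, which should set the (S)-configured benzylic carbon of 8. On warming, the lithium sulfinamide nitrogen closes the piperidine by 6-exo-tet displacement of chloride, helped by halide exchange with the LiI formed in the alkylation, forming N–C6. The closest known reaction types are the α-alkylation of N-tert-butanesulfinyl ketimine aza-enolates and the reductive cyclization of ω-chloro N-sulfinyl ketimines with LiBHEt3 to 2-aryl pyrrolidines and piperidines. The step needs mono-alkylation at carbon, secured by the iodide/chloride reactivity gap, the low temperature and the single enolisable methyl group, and it needs facial selectivity, secured by the E geometry that the 2,6-dibenzyloxyaryl group enforces together with the auxiliary.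

Step 5
Reactants: 9 (2S)-2-[2,6-bis(benzyloxy)-4-(methoxymethoxy)phenyl]-1-[(R)-tert-butylsulfinyl]piperidine
Product: 12 3,5-bis(benzyloxy)-4-[(2S)-1-methylpiperidin-2-yl]phenol, via secondary amine MOM ether 10 (not isolated), via N-methyl amine MOM ether 11 (not isolated)
Conditions: HCl (4 M in dioxane, 2 equiv), MeOH, 0 °C; evaporate; then aq. HCHO, NaBH(OAc)3, NaOAc, THF, rt; then 3 M HCl, MeOH, 40 °C; NaHCO3 work-up
Reagents that add atoms: formaldehyde (C=O)
Why: Acidic methanolysis of the N–S bond, reductive amination with formaldehyde while the phenol is still masked (so that no Mannich reaction of the electron-rich ring competes) and acid hydrolysis of the MOM acetal are standard operations that touch no bond at the stereocenter.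

Step 6
Reactants: 12 3,5-bis(benzyloxy)-4-[(2S)-1-methylpiperidin-2-yl]phenol
Product: 13 1-{2,4-bis(benzyloxy)-6-hydroxy-3-[(2S)-1-methylpiperidin-2-yl]phenyl}ethan-1-one
Conditions: Ac2O (1.5 equiv), BF3·OEt2, CH2Cl2, 0 °C → rt; then aq. NaHCO3, MeOH, 40 °C
Reagents that add atoms: acetic anhydride (CC(=O)OC(C)=O)
Why: BF3-mediated Friedel–Crafts acetylation (through the aryl acetate and a Fries-type shift) of a strongly activated phenol whose only two free ring positions are equivalent by symmetry and both ortho to the hydroxyl group, so only one regioisomer is possible, while the amine is masked as its BF3 adduct.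

Step 7
Reactants: 13 1-{2,4-bis(benzyloxy)-6-hydroxy-3-[(2S)-1-methylpiperidin-2-yl]phenyl}ethan-1-one
Product: 15 5,7-bis(benzyloxy)-6-[(2S)-1-methylpiperidin-2-yl]-4H-chromen-4-one, via enaminone 14 (not isolated)
Conditions: Me2NCH(OMe)2, toluene, 70 °C; evaporate; then AcOH, 60 °C
Reagents that add atoms: N,N-dimethylformamide dimethyl acetal (COC(OC)N(C)C)
Why: Condensation of the methyl ketone with the formamide acetal gives the enaminone, and acid promotes conjugate addition of the only free phenol oxygen with loss of dimethylamine (standard chromone synthesis), which places the piperidine at C6 because that oxygen is para to it.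

Step 8
Reactants: 15 5,7-bis(benzyloxy)-6-[(2S)-1-methylpiperidin-2-yl]-4H-chromen-4-one; 16 [4-(benzyloxy)phenyl]boronic acid
Product: 17 (2S)-5,7-bis(benzyloxy)-2-[4-(benzyloxy)phenyl]-6-[(2S)-1-methylpiperidin-2-yl]-2,3-dihydro-4H-chromen-4-one
Conditions: [Rh(OH)(cod)]2 (cat.), (S)-MeO-F12-BIPHEP [(S)-(6,6'-dimethoxybiphenyl-2,2'-diyl)bis[bis(3,4,5-trifluorophenyl)phosphine]] (cat.), 16 (2.5 equiv), toluene, H2O (few equiv), 40 °C
Reagents that add atoms: none
Why: Hayashi–Miyaura rhodium-catalysed asymmetric 1,4-addition of an arylboronic acid to a chromone with an electron-poor biaryl bisphosphine; the chiral ligand alone selects the face of C2 and should give the 2S flavanone irrespective of the remote piperidine center, and the near-neutral, low-water medium limits ring opening to the chalcone.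

Step 9
Reactants: 17 (2S)-5,7-bis(benzyloxy)-2-[4-(benzyloxy)phenyl]-6-[(2S)-1-methylpiperidin-2-yl]-2,3-dihydro-4H-chromen-4-one
Product: 18 (2S)-5,7-dihydroxy-2-(4-hydroxyphenyl)-6-[(2S)-1-methylpiperidin-2-yl]-2,3-dihydro-4H-chromen-4-one
Conditions: H2 (1 atm), Pd/C, EtOAc–MeOH, rt
Reagents that add atoms: none
Why: Hydrogenolysis of the three aryl benzyl ethers over palladium on carbon under neutral conditions should leave the flavanone ketone and both stereocenters untouched, since neither acid nor base is present.

Compound list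
1 | 2',4',6'-trihydroxyacetophenone | CC(=O)c1c(O)cc(O)cc1O | starting material
2 | 1-[2,6-dihydroxy-4-(methoxymethoxy)phenyl]ethan-1-one | COCOc1cc(O)c(C(C)=O)c(O)c1 | intermediate
3 | 1-[2,6-bis(benzyloxy)-4-(methoxymethoxy)phenyl]ethan-1-one | COCOc1cc(OCc2ccccc2)c(C(C)=O)c(OCc2ccccc2)c1 | intermediate
4 | (R)-2-methylpropane-2-sulfinamide | CC(C)(C)[S@@](=O)N | starting material
5 | (R,E)-N-{1-[2,6-bis(benzyloxy)-4-(methoxymethoxy)phenyl]ethylidene}-2-methylpropane-2-sulfinamide | CC(C)(C)[S@@](=O)/N=C(\C)c1c(OCc2ccccc2)cc(OCOC)cc1OCc1ccccc1 | intermediate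
6 | 1-chloro-3-iodopropane | ClCCCI | starting material
7 | (R,E)-N-{1-[2,6-bis(benzyloxy)-4-(methoxymethoxy)phenyl]-5-chloropentylidene}-2-methylpropane-2-sulfinamide | CC(C)(C)[S@@](=O)/N=C(\CCCCCl)c1c(OCc2ccccc2)cc(OCOC)cc1OCc1ccccc1 | intermediate
8 | (R)-N-{(1S)-1-[2,6-bis(benzyloxy)-4-(methoxymethoxy)phenyl]-5-chloropentyl}-2-methylpropane-2-sulfinamide, formed as its lithium salt | CC(C)(C)[S@@](=O)N[C@@H](CCCCCl)c1c(OCc2ccccc2)cc(OCOC)cc1OCc1ccccc1 | intermediate
9 | (2S)-2-[2,6-bis(benzyloxy)-4-(methoxymethoxy)phenyl]-1-[(R)-tert-butylsulfinyl]piperidine | CC(C)(C)[S@@](=O)N1CCCC[C@H]1c1c(OCc2ccccc2)cc(OCOC)cc1OCc1ccccc1 | intermediate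
10 | (2S)-2-[2,6-bis(benzyloxy)-4-(methoxymethoxy)phenyl]piperidine | N1CCCC[C@H]1c1c(OCc2ccccc2)cc(OCOC)cc1OCc1ccccc1 | intermediate
11 | (2S)-2-[2,6-bis(benzyloxy)-4-(methoxymethoxy)phenyl]-1-methylpiperidine | CN1CCCC[C@H]1c1c(OCc2ccccc2)cc(OCOC)cc1OCc1ccccc1 | intermediate
12 | 3,5-bis(benzyloxy)-4-[(2S)-1-methylpiperidin-2-yl]phenol | CN1CCCC[C@H]1c1c(OCc2ccccc2)cc(O)cc1OCc1ccccc1 | intermediate
13 | 1-{2,4-bis(benzyloxy)-6-hydroxy-3-[(2S)-1-methylpiperidin-2-yl]phenyl}ethan-1-one | CN1CCCC[C@H]1c1c(OCc2ccccc2)cc(O)c(C(C)=O)c1OCc1ccccc1 | intermediate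
14 | (E)-1-{2,4-bis(benzyloxy)-6-hydroxy-3-[(2S)-1-methylpiperidin-2-yl]phenyl}-3-(dimethylamino)prop-2-en-1-one | CN1CCCC[C@H]1c1c(OCc2ccccc2)cc(O)c(C(=O)/C=C/N(C)C)c1OCc1ccccc1 | intermediate
15 | 5,7-bis(benzyloxy)-6-[(2S)-1-methylpiperidin-2-yl]-4H-chromen-4-one | CN1CCCC[C@H]1c1c(OCc2ccccc2)cc2occc(=O)c2c1OCc1ccccc1 | intermediate
16 | [4-(benzyloxy)phenyl]boronic acid | OB(O)c1ccc(OCc2ccccc2)cc1 | starting material
17 | (2S)-5,7-bis(benzyloxy)-2-[4-(benzyloxy)phenyl]-6-[(2S)-1-methylpiperidin-2-yl]-2,3-dihydro-4H-chromen-4-one | CN1CCCC[C@H]1c1c(OCc2ccccc2)cc2c(c1OCc1ccccc1)C(=O)C[C@@H](c1ccc(OCc3ccccc3)cc1)O2 | intermediate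
18 | (2S)-5,7-dihydroxy-2-(4-hydroxyphenyl)-6-[(2S)-1-methylpiperidin-2-yl]-2,3-dihydro-4H-chromen-4-one | CN1CCCC[C@H]1c1c(O)cc2c(c1O)C(=O)C[C@@H](c1ccc(O)cc1)O2 | target

Total step count: 9
Longest linear sequence: 9 steps (1 → 18)

Steps most likely to fail

Step 4. The aza-enolate may be alkylated twice through proton exchange with the mono-alkylated ketimine, the six-membered closure of the hindered sulfinamide anion may be slow enough for the chloride to be lost by reduction, and facial selectivity may erode if the congested ketimine is reduced through both imine geometries. The fallback sets out from ketone 3 and lets a catalyst instead of the auxiliary set the stereocenter. Condensation with methylamine (MeNH2 in THF, Ti(OiPr)4) should give (E)-1-[2,6-bis(benzyloxy)-4-(methoxymethoxy)phenyl]-N-methylethan-1-imine F1. Its lithium aza-enolate (LDA, THF, −78 °C) is alkylated with 1-bromo-3-chloropropane, and heating in MeCN closes the ring by N-alkylation to 6-[2,6-bis(benzyloxy)-4-(methoxymethoxy)phenyl]-1-methyl-2,3,4,5-tetrahydropyridin-1-ium chloride F2. Asymmetric hydrogenation of this cyclic iminium salt (H2, [Ir(cod)Cl]2 with the SegPhos enantiomer that delivers the S amine) should give compound 11, where the fallback comes back to the route; 11 is taken through the last stage of step 5.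

Step 8. Carbometalation of the electron-rich, hindered chromone may be slow (with the tertiary amine competing for rhodium), protodeboronation may outrun addition, and base-induced ring opening of the flavanone to the chalcone may erase the configuration at C2. The fallback sets out from acetophenone 13. Claisen–Schmidt condensation with 4-(benzyloxy)benzaldehyde (KOH, EtOH, rt) should give (E)-1-{2,4-bis(benzyloxy)-6-hydroxy-3-[(2S)-1-methylpiperidin-2-yl]phenyl}-3-[4-(benzyloxy)phenyl]prop-2-en-1-one F3. Oxa-Michael ring closure (NaOAc, EtOH, reflux) should give 17 together with its (2R) epimer (2R)-5,7-bis(benzyloxy)-2-[4-(benzyloxy)phenyl]-6-[(2S)-1-methylpiperidin-2-yl]-2,3-dihydro-4H-chromen-4-one F4. The two are diastereomers because of the fixed piperidine center, so they should be separable by chromatography or crystallisation, and the unwanted epimer can be returned to the equilibrium under the same conditions. The fallback comes back at compound 17.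

Step 6. The Lewis acid may cleave the benzyl ether next to the new ketone, which would free both ortho oxygens and remove the regiochemical control of step 7, or it may ionise the benzylic C–N bond and scramble the piperidine center. The fallback sets out from phenol 12 and avoids Lewis acid altogether. Iodination of the trifluoroacetate salt ortho to the hydroxyl group (N-iodosuccinimide, CF3CO2H, CH2Cl2, 0 °C) should give 3,5-bis(benzyloxy)-2-iodo-4-[(2S)-1-methylpiperidin-2-yl]phenol F5. Stille coupling with tributyl(1-ethoxyvinyl)stannane (Pd(PPh3)4, toluene, 90 °C) should give 3,5-bis(benzyloxy)-2-(1-ethoxyvinyl)-4-[(2S)-1-methylpiperidin-2-yl]phenol F6, and dilute aqueous HCl in THF at rt hydrolyses the enol ether to compound 13, where the fallback comes back to the route.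

Further compounds
F1 | step 4 | (E)-1-[2,6-bis(benzyloxy)-4-(methoxymethoxy)phenyl]-N-methylethan-1-imine | C/N=C(\C)c1c(OCc2ccccc2)cc(OCOC)cc1OCc1ccccc1
F2 | step 4 | 6-[2,6-bis(benzyloxy)-4-(methoxymethoxy)phenyl]-1-methyl-2,3,4,5-tetrahydropyridin-1-ium chloride | C[N+]1=C(CCCC1)c1c(OCc2ccccc2)cc(OCOC)cc1OCc1ccccc1.[Cl-]
F3 | step 8 | (E)-1-{2,4-bis(benzyloxy)-6-hydroxy-3-[(2S)-1-methylpiperidin-2-yl]phenyl}-3-[4-(benzyloxy)phenyl]prop-2-en-1-one | CN1CCCC[C@H]1c1c(OCc2ccccc2)cc(O)c(C(=O)/C=C/c2ccc(OCc3ccccc3)cc2)c1OCc1ccccc1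
F4 | step 8 | (2R)-5,7-bis(benzyloxy)-2-[4-(benzyloxy)phenyl]-6-[(2S)-1-methylpiperidin-2-yl]-2,3-dihydro-4H-chromen-4-one | CN1CCCC[C@H]1c1c(OCc2ccccc2)cc2c(c1OCc1ccccc1)C(=O)C[C@H](c1ccc(OCc3ccccc3)cc1)O2
F5 | step 6 | 3,5-bis(benzyloxy)-2-iodo-4-[(2S)-1-methylpiperidin-2-yl]phenol | CN1CCCC[C@H]1c1c(OCc2ccccc2)cc(O)c(I)c1OCc1ccccc1
F6 | step 6 | 3,5-bis(benzyloxy)-2-(1-ethoxyvinyl)-4-[(2S)-1-methylpiperidin-2-yl]phenol | CN1CCCC[C@H]1c1c(OCc2ccccc2)cc(O)c(C(=C)OCC)c1OCc1ccccc1
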